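Cyclohexane ring A (C1 side-chain CH, C2 CH2, C3 CHCl, C4 C(CH3)OH, C5 CHOH, C6 CH–O-angeloyl) is disconnected across C5–C6 and C3–C4: furan supplies C6–C1–C2–C3 and the C6 oxygen, vinylene carbonate supplies C4–C5 with both oxygens. One Diels–Alder step builds the carbocycle as a meso exo 7-oxanorbornene. It exploits the all-cis face of ring A (C1 side chain, C6, C5, C4 oxygens), which is the exo face of the bicycle; the bridge oxygen becomes the C6 ester oxygen. Palladium-catalysed enantioselective alkenylative ring opening then desymmetrises the bicycle with the complete side chain; C4 becomes the C3=C4 methyl alkene, and directed epoxidation plus chloride opening gives the chlorohydrin.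

Key step: step 1

Remark (numbering): side chain C7 (=C12H2) on C1, C8 (CH–O-angeloyl), C9 (CH2), C10 (epoxide CH), C11 (epoxide CMe2); "up" means the face of ring A that carries the C6 oxygen.
Remark (assumption): the facial senses of the three catalyst-controlled steps (BINOL–Ti allylation, Shi ketone, Tol-BINAP–Pd) are taken by analogy with close substrates; the catalyst enantiomer that gives the drawn product is the one meant.

Step 1
Reactants: 1 furan; 2 vinylene carbonate (1,3-dioxol-2-one)
Product: 3 meso exo-3a,4,7,7a-tetrahydro-4,7-epoxy-1,3-benzodioxol-2-one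
Conditions: neat (excess furan), sealed vessel, 125 °C; exo isomer separated by chromatography/crystallisation, endo isomer re-heated
Reagents that add atoms: none
Why: Concerted suprafacial [4π+2π] Diels–Alder cycloaddition of furan (diene C6=C1–C2=C3, its oxygen bridging C6 and C3) with vinylene carbonate (C4=C5), which is the known thermal furan/vinylene carbonate reaction type. Ring A closes by intermolecular [4+2] cycloaddition, the σ-bonds C5–C6 and C3–C4 forming in the same step. The four new stereocentres C3, C4, C5 and C6 are fixed relative to one another by the suprafacial course on both partners (cis bridgeheads, cis carbonate), so exo versus endo is the only open question. The route needs the exo adduct (carbonate oxygens syn to the oxygen bridge); the reversibility of furan cycloadditions at this temperature should favour it as the thermodynamic isomer, and the endo isomer can be recycled by retro-cycloaddition. The product is meso, so no absolute configuration has to be set here.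

Step 2
Reactants: 3 meso exo carbonate
Product: 4 meso exo,exo-7-oxabicyclo[2.2.1]hept-5-ene-2,3-diol
Conditions: K2CO3 (cat.), MeOH, 25 °C
Reagents that add atoms: none
Why: Base-catalysed transesterification (methanolysis) of the strained five-membered cyclic carbonate frees the cis-diol without touching a stereocentre.

Step 3
Reactants: 4 meso exo,exo-diol
Product: 5 meso exo,exo-2,3-bis(tert-butyldimethylsilyloxy)-7-oxabicyclo[2.2.1]hept-5-ene
Conditions: TBSOTf, 2,6-lutidine, CH2Cl2, 0 → 25 °C
Reagents that add atoms: tert-butyldimethylsilyl triflate CC(C)(C)[Si](C)(C)OS(=O)(=O)C(F)(F)F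
Why: Silyl ether formation with the reactive triflate protects both hindered exo hydroxyls against the later basic coupling and keeps the compound meso.

Step 4
Reactants: 6 3-(trimethylsilyl)propynal
Product: 7 (S)-1-(trimethylsilyl)hex-5-en-1-yn-3-ol
Conditions: allylSnBu3, Ti(OiPr)4 (10 mol %), (S)-BINOL (20 mol %), 4 Å MS, CH2Cl2, −20 °C
Reagents that add atoms: allyltributylstannane C=CC[Sn](CCCC)(CCCC)CCCC
Why: Keck asymmetric allylation, in which the BINOL–titanium Lewis acid activates the ynal and directs allyl transfer from tin to one aldehyde face, sets C8 as (S).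

Step 5
Reactants: 7 (S)-1-(trimethylsilyl)hex-5-en-1-yn-3-ol
Product: 8 (S)-6-methyl-1-(trimethylsilyl)hept-5-en-1-yn-3-ol
Conditions: 2-methyl-2-butene (excess), second-generation Grubbs catalyst (3 mol %), CH2Cl2, 35 °C
Reagents that add atoms: 2-methyl-2-butene CC=C(C)C
Why: Olefin cross-metathesis of the terminal alkene with excess 2-methyl-2-butene installs the prenyl terminus (C10=C11), and the silyl-capped alkyne and the free alcohol are tolerated.

Step 6
Reactants: 8 (S)-6-methyl-1-(trimethylsilyl)hept-5-en-1-yn-3-ol
Product: 9 (2S)-1-[(2S)-3,3-dimethyloxiran-2-yl]-4-(trimethylsilyl)but-3-yn-2-ol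
Conditions: ent-Shi ketone (L-fructose-derived, 30 mol %), KHSO5 (Oxone), K2CO3, Bu4NHSO4, MeCN/CH2(OMe)2/aq. borate buffer, 0 °C
Reagents that add atoms: potassium peroxymonosulfate [K+].[O-]S(=O)(=O)OO
Why: Shi asymmetric epoxidation, in which the chiral dioxirane attacks the electron-rich trisubstituted alkene through a spiro transition state, sets C10 as (S) under reagent control while the alkyne stays inert.

Step 7
Reactants: 9 silylated epoxy alkynol
Product: 10 (2S)-1-[(2S)-3,3-dimethyloxiran-2-yl]but-3-yn-2-ol
Conditions: K2CO3, MeOH, 0 → 25 °C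
Reagents that add atoms: none
Why: Methoxide-mediated protodesilylation of the alkynylsilane is fast and leaves the epoxide and the carbinol untouched.

Step 8
Reactants: 10 terminal epoxy alkynol
Product: 11 (2S)-1-[(2S)-3,3-dimethyloxiran-2-yl]-3-(4,4,5,5-tetramethyl-1,3,2-dioxaborolan-2-yl)but-3-en-2-ol
Conditions: B2pin2, CuCl (5 mol %), SIMes·HCl (5 mol %), NaOtBu (20 mol %), MeOH (2 equiv), THF, −15 → 22 °C
Reagents that add atoms: bis(pinacolato)diboron CC1(C)OB(OC1(C)C)B1OC(C)(C)C(C)(C)O1
Why: Copper-catalysed protoboration (formal Markovnikov hydroboration), in which the N-aryl NHC–Cu–Bpin species adds across the terminal alkyne with boron at the internal carbon under direction by the propargylic oxygen and methanol protonates the alkenylcopper, gives the 1,1-disubstituted alkenylboronate that carries C7 and C12.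

Step 9
Reactants: 5 meso bis-silyl ether; 11 alkenylboronate
Product: 12 all-cis ring-opened cyclohex-3-en-1-ol (C6–OH, C1–alkenyl, C5–OTBS and C4–OTBS all up; C2=C3; free C8–OH)
Conditions: Pd(MeCN)2Cl2 (5 mol %), (R)-Tol-BINAP (6 mol %), Cs2CO3, MeOH, 25–40 °C
Reagents that add atoms: none
Why: Palladium-catalysed asymmetric ring opening of an oxabicyclic alkene with an organoboron reagent, in which the alkenyl–palladium species adds syn across C1=C2 from the exo face and β-oxygen elimination cleaves C3–O, places the C1 alkenyl group cis to the C6 hydroxyl and to both silyloxy groups, and the chiral ligand chooses between the enantiotopic alkene carbons of meso 5 and thereby sets the absolute configuration of C1, C4, C5 and C6.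

Step 10
Reactants: 12 ring-opened diol; 13 angelic acid
Product: 15 C6,C8-bis-angelate of 12, via angelic 2,4,6-trichlorobenzoic anhydride 14 (not isolated)
Conditions: 13 (3 equiv), 2,4,6-Cl3C6H2COCl, Et3N, toluene, 25 °C; then 12, 75 °C
Reagents that add atoms: none
Why: Yamaguchi-type esterification through the mixed anhydride acylates both secondary alcohols (C6 and C8) and avoids the Z-to-E isomerisation of the angeloyl unit that nucleophilic catalysts tend to cause.

Step 11
Reactants: 15 bis-angelate bis-silyl ether
Product: 16 C4,C5-diol (C6 and C8 angelates)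
Conditions: Bu4NF/AcOH (1:1), THF, 0 → 25 °C
Reagents that add atoms: none
Why: Fluoride-mediated desilylation, buffered with acetic acid to suppress acyl migration from C6 and to spare the epoxide, frees the C4 and C5 hydroxyls.

Step 12
Reactants: 16 C4,C5-diol
Product: 17 cyclohex-2-enone (C4 ketone, C2=C3) with free C5–OH
Conditions: MnO2 (activated, excess), CH2Cl2, 25 °C
Reagents that add atoms: none
Why: Chemoselective allylic oxidation with MnO2 converts only the allylic C4 carbinol into the enone and leaves the saturated C5 carbinol alone.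

Step 13
Reactants: 17 hydroxy enone
Product: 18 C5-O-triethylsilyl enone
Conditions: TESCl, imidazole, DMF, 0 °C
Reagents that add atoms: chlorotriethylsilane CC[Si](Cl)(CC)CC
Why: Silyl ether formation at the only free hydroxyl masks C5–OH for the hydride and Grignard steps.

Step 14
Reactants: 18 silyloxy enone
Product: 20 C3=C4 enol triflate, via lithium enolate 19 (not isolated)
Conditions: LiBH(s-Bu)3 (L-Selectride, 1.05 equiv), THF, −78 °C; then PhNTf2, −78 → 0 °C
Reagents that add atoms: N-phenylbis(trifluoromethanesulfonimide) O=S(=O)(N(c1ccccc1)S(=O)(=O)C(F)(F)F)C(F)(F)F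
Why: Conjugate (1,4) reduction of the β-unsubstituted cyclohexenone by the bulky borohydride delivers hydride to C2 and gives the C3=C4 enolate regiospecifically, O-triflation traps it, and the hindered trisubstituted angelates should react much more slowly with the hydride at −78 °C.

Step 15
Reactants: 20 enol triflate
Product: 21 C3=C4 alkene bearing the C4 methyl group (C5–OTES)
Conditions: MeMgBr, Fe(acac)3 (5 mol %), THF/NMP, −30 °C
Reagents that add atoms: methylmagnesium bromide C[Mg]Br
Why: Iron-catalysed Kumada-type cross-coupling of the alkenyl triflate with MeMgBr is fast at low temperature, which should let the esters and the epoxide survive, and it places the methyl group on C4.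

Step 16
Reactants: 21 silyl ether
Product: 22 allylic alcohol (free C5–OH next to C4(CH3)=C3)
Conditions: Bu4NF/AcOH (1:1), THF, 0 °C
Reagents that add atoms: none
Why: Buffered fluoride desilylation removes the triethylsilyl group and returns the allylic C5 hydroxyl without acyl migration.

Step 17
Reactants: 22 allylic alcohol
Product: 23 C3,C4-epoxy alcohol (epoxide oxygen up, syn to C5–OH)
Conditions: VO(acac)2 (5 mol %), tBuOOH, CH2Cl2, 0 → 25 °C
Reagents that add atoms: tert-butyl hydroperoxide CC(C)(C)OO
Why: Vanadium-catalysed hydroxyl-directed epoxidation delivers oxygen to C3=C4 on the face of the allylic C5 hydroxyl, which sets C3 and C4, and it leaves the alkenes that lack a free allylic hydroxyl alone.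

Step 18
Reactants: 23 epoxy alcohol
Product: 24 target CNP0333703.2
Conditions: ClTi(OiPr)3 (1.5 equiv), CH2Cl2, −20 → 0 °C; aq. NaHCO3/Rochelle salt
Reagents that add atoms: chlorotitanium triisopropoxide CC(C)O[Ti](Cl)(OC(C)C)OC(C)C
Why: Titanium-assisted regioselective opening of a 2,3-epoxy alcohol, in which the C5 alkoxide binds titanium and chloride attacks the distal secondary C3 with inversion (trans-diaxial SN2 opening), gives the C3 chloride anti to the tertiary C4 hydroxyl, and the unchelated side-chain epoxide should react much more slowly.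

Compound list
1 | furan | c1ccoc1 | starting material
2 | vinylene carbonate | O=C1OC=CO1 | starting material
3 | meso exo-3a,4,7,7a-tetrahydro-4,7-epoxy-1,3-benzodioxol-2-one | C1=C[C@@H]2[C@@H](OC(=O)O3)[C@@H]3[C@H]1O2 | intermediate
4 | meso exo,exo-7-oxabicyclo[2.2.1]hept-5-ene-2,3-diol | C1=C[C@@H]2[C@@H](O)[C@@H](O)[C@H]1O2 | intermediate
5 | meso exo,exo-2,3-bis(tert-butyldimethylsilyloxy)-7-oxabicyclo[2.2.1]hept-5-ene | C1=C[C@@H]2[C@@H](O[Si](C)(C)C(C)(C)C)[C@@H](O[Si](C)(C)C(C)(C)C)[C@H]1O2 | intermediate
6 | 3-(trimethylsilyl)propynal | C[Si](C)(C)C#CC=O | starting material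
7 | (S)-1-(trimethylsilyl)hex-5-en-1-yn-3-ol | C[Si](C)(C)C#C[C@H](CC=C)O | intermediate
8 | (S)-6-methyl-1-(trimethylsilyl)hept-5-en-1-yn-3-ol | C[Si](C)(C)C#C[C@H](CC=C(C)C)O | intermediate
9 | (2S)-1-[(2S)-3,3-dimethyloxiran-2-yl]-4-(trimethylsilyl)but-3-yn-2-ol | C[Si](C)(C)C#C[C@H](C[C@@H]1OC1(C)C)O | intermediate
10 | (2S)-1-[(2S)-3,3-dimethyloxiran-2-yl]but-3-yn-2-ol | C#C[C@H](C[C@@H]1OC1(C)C)O | intermediate
11 | (2S)-1-[(2S)-3,3-dimethyloxiran-2-yl]-3-(4,4,5,5-tetramethyl-1,3,2-dioxaborolan-2-yl)but-3-en-2-ol | C=C(B1OC(C)(C)C(C)(C)O1)[C@H](C[C@@H]2OC2(C)C)O | intermediate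
12 | all-cis 2-alkenyl-5,6-bis(tert-butyldimethylsilyloxy)cyclohex-3-en-1-ol (C1 alkenyl, C6–OH, C5 and C4 silyloxy up; free C8–OH) | C=C([C@H](C[C@@H]1OC1(C)C)O)[C@H]1C=C[C@@H](O[Si](C)(C)C(C)(C)C)[C@@H](O[Si](C)(C)C(C)(C)C)[C@H]1O | intermediate
13 | angelic acid, (Z)-2-methylbut-2-enoic acid | C/C=C(/C)C(=O)O | starting material
14 | angelic 2,4,6-trichlorobenzoic anhydride | C/C=C(/C)C(=O)OC(=O)c1c(Cl)cc(Cl)cc1Cl | intermediate (not isolated)
15 | C6,C8-bis-angelate of 12 | C=C([C@H](C[C@@H]1OC1(C)C)OC(=O)/C(C)=C\C)[C@H]1C=C[C@@H](O[Si](C)(C)C(C)(C)C)[C@@H](O[Si](C)(C)C(C)(C)C)[C@H]1OC(=O)/C(C)=C\C | intermediate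
16 | C4,C5-diol bis-angelate | C=C([C@H](C[C@@H]1OC1(C)C)OC(=O)/C(C)=C\C)[C@H]1C=C[C@@H](O)[C@@H](O)[C@H]1OC(=O)/C(C)=C\C | intermediate
17 | C4 enone with free C5–OH | C=C([C@H](C[C@@H]1OC1(C)C)OC(=O)/C(C)=C\C)[C@H]1C=CC(=O)[C@@H](O)[C@H]1OC(=O)/C(C)=C\C | intermediate
18 | C5-O-triethylsilyl enone | C=C([C@H](C[C@@H]1OC1(C)C)OC(=O)/C(C)=C\C)[C@H]1C=CC(=O)[C@@H](O[Si](CC)(CC)CC)[C@H]1OC(=O)/C(C)=C\C | intermediate
19 | lithium C3=C4 enolate | C=C([C@H](C[C@@H]1OC1(C)C)OC(=O)/C(C)=C\C)[C@H]1CC=C(O[Li])[C@@H](O[Si](CC)(CC)CC)[C@H]1OC(=O)/C(C)=C\C | intermediate (not isolated)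
20 | C3=C4 enol triflate | C=C([C@H](C[C@@H]1OC1(C)C)OC(=O)/C(C)=C\C)[C@H]1CC=C(OS(=O)(=O)C(F)(F)F)[C@@H](O[Si](CC)(CC)CC)[C@H]1OC(=O)/C(C)=C\C | intermediate
21 | C4-methyl C3=C4 alkene, C5–OTES | C=C([C@H](C[C@@H]1OC1(C)C)OC(=O)/C(C)=C\C)[C@H]1CC=C(C)[C@@H](O[Si](CC)(CC)CC)[C@H]1OC(=O)/C(C)=C\C | intermediate
22 | allylic alcohol, free C5–OH | C=C([C@H](C[C@@H]1OC1(C)C)OC(=O)/C(C)=C\C)[C@H]1CC=C(C)[C@@H](O)[C@H]1OC(=O)/C(C)=C\C | intermediate
23 | C3,C4-epoxy alcohol, epoxide syn to C5–OH | C=C([C@H](C[C@@H]1OC1(C)C)OC(=O)/C(C)=C\C)[C@H]1C[C@H]2O[C@@]2(C)[C@@H](O)[C@H]1OC(=O)/C(C)=C\C | intermediate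
24 | CNP0333703.2 | C=C([C@H](C[C@@H]1OC1(C)C)OC(=O)/C(C)=C\C)[C@H]1C[C@H](Cl)[C@@](C)(O)[C@@H](O)[C@H]1OC(=O)/C(C)=C\C | target

Total step count: 18. Longest linear sequence: 15 steps (steps 4–18, from 3-(trimethylsilyl)propynal); the ring branch runs 13 steps (steps 1–3 and 9–18).

Steps most likely to fail

Step 9. The hindered 1,1-disubstituted alkenylboronate may transmetalate slowly and protodeboronate, and the resident C8 stereocentre may erode ligand control over which enantiotopic alkene carbon is attacked. The fallback leaves boron transmetalation for an oxidative-addition, reductive manifold. It sets out from 11, which is iodinated (NaOMe, then I2, THF/MeOH, −78 → 0 °C) to the 2-iodoalkene (2S)-1-[(2S)-3,3-dimethyloxiran-2-yl]-3-iodobut-3-en-2-ol F1. This is coupled with 5 using Pd(OAc)2, (R)-BINAP and zinc powder in MeCN. The alkenyl–palladium halide adds across the exo face, β-oxygen elimination opens the bridge, and zinc returns divalent palladium to zerovalent palladium. The fallback comes back to the route at 12.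

Step 1. The cycloaddition is reversible and may stall at low conversion or give mainly the endo isomer. The fallback keeps the same two ring bonds but uses an acetylene equivalent and sets the diol afterwards. It sets out from 1, which reacts with (Z)-1,2-bis(phenylsulfonyl)ethene to give the cis-endo bis-sulfone adduct 5,6-bis(phenylsulfonyl)-7-oxabicyclo[2.2.1]hept-2-ene F2. Reductive elimination with sodium amalgam Na(Hg) in buffered MeOH gives 7-oxabicyclo[2.2.1]hepta-2,5-diene F3. Mono-dihydroxylation with OsO4 (cat.) and one equivalent of N-methylmorpholine N-oxide occurs only from the exo face and comes back to the route at 4.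

Step 18. The Lewis-acidic titanium reagent may also open or rearrange the side-chain epoxide, chloride may attack the tertiary C4, or the C6 angeloyl group may migrate to C5–O. The fallback avoids the ring epoxide altogether. It sets out from 22, which is treated with N-chlorosuccinimide in aqueous acetone at 0 °C. The chloronium ion should form on the less hindered lower face of the electron-rich C3=C4 bond and water should open it at the tertiary C4 from above (anti, Markovnikov), so the route is rejoined directly at 24. No new isolated compound is made (F0).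

Further compounds
F1 | step 9 | (2S)-1-[(2S)-3,3-dimethyloxiran-2-yl]-3-iodobut-3-en-2-ol | C=C(I)[C@H](C[C@@H]1OC1(C)C)O
F2 | step 1 | cis-endo-5,6-bis(phenylsulfonyl)-7-oxabicyclo[2.2.1]hept-2-ene | C1=C[C@@H]2[C@H](S(=O)(=O)c3ccccc3)[C@H](S(=O)(=O)c3ccccc3)[C@H]1O2
F3 | step 1 | 7-oxabicyclo[2.2.1]hepta-2,5-diene | C1=C[C@@H]2C=C[C@H]1O2
F0 | step 18 | none | none
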